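The route rests on cutting the bond between the first CH2 of the dienyl chain and the exocyclic acyl carbon. The key step exploits that this acyl carbon, ring carbon C2 and the ring C1 carbonyl form a 1,3-dicarbonyl unit whose exocyclic end is at the carboxylic acid level, while ring carbons C3 to C6 with the C6 hydroxyl are the γ-lactone of (R)-5-oxooxolane-2-carboxylic acid. A Fukuyama coupling joins the C17 dienylzinc chloride to a β-keto thioester that carries this lactone and gives the full linear polyketone with the stereocentre already in place. A polyketide-like Claisen ring closure onto the lactone then forms the six-membered ring and frees the hydroxyl.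

Key step: step 5

Remark: the target is treated as one enol tautomer of a 2-acylcyclohexane-1,3-dione (all tautomers count as the same compound); ring atoms are numbered C1 (carbonyl next to the carbinol), C2 (acyl-bearing carbon), C3 (enol carbon), C4, C5 and C6 (carbinol carbon, R).

Step 1
Reactants: 1 1-phenyl-1H-tetrazole-5-thiol; 2 1-bromo-6-chlorohexane
Product: 3 5-[(6-chlorohexyl)sulfanyl]-1-phenyl-1H-tetrazole
Conditions: K2CO3, acetone, rt
Reagents that add atoms: none
Why: SN2 S-alkylation of the acidic thiol should occur at the more reactive C–Br end and leave the primary chloride for later use.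

Step 2
Reactants: 3 5-[(6-chlorohexyl)sulfanyl]-1-phenyl-1H-tetrazole
Product: 4 5-[(6-chlorohexyl)sulfonyl]-1-phenyl-1H-tetrazole
Conditions: 30% H2O2, (NH4)6Mo7O24·4H2O (cat.), EtOH, 0 °C to rt
Reagents that add atoms: hydrogen peroxide, OO
Why: Molybdate-catalysed oxidation of a sulfide to the sulfone is the standard entry to Julia–Kocienski reagents and should not touch the alkyl chloride or the tetrazole.

Step 3
Reactants: 4 5-[(6-chlorohexyl)sulfonyl]-1-phenyl-1H-tetrazole; 5 (2E)-undec-2-enal
Product: 6 (6E,8E)-1-chloroheptadeca-6,8-diene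
Conditions: KN(SiMe3)2, DME, −78 °C, 15 min; then 5, −78 °C to rt
Reagents that add atoms: none
Why: Julia–Kocienski olefination (carbanion addition to the aldehyde, Smiles rearrangement, loss of SO2 and the tetrazololate) is expected to give mainly the new E alkene while the E alkene of 5 is kept, and the short metalation at −78 °C should spare the primary chloride.

Step 4
Reactants: 7 (2R)-5-oxooxolane-2-carboxylic acid; 8 2,2-dimethyl-1,3-dioxane-4,6-dione (Meldrum's acid)
Product: 10 S-ethyl 3-oxo-3-[(2R)-5-oxooxolan-2-yl]propanethioate, via acyl Meldrum's acid 9 (not isolated)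
Conditions: DCC, DMAP, CH2Cl2, 0 °C to rt; filter, concentrate; then EtSH, toluene, 80 °C (sealed tube)
Reagents that add atoms: ethanethiol, CCS
Why: C-acylation of Meldrum's acid by the carbodiimide-activated acid, then thermolysis to the acylketene (loss of acetone and CO2) and trapping by the thiol, is the Meldrum's acid route to β-keto thioesters; the stereocentre should stay intact because the carbonyl next to it is held first as the Meldrum's acid enol and then as a neutral ketone.

Step 5
Reactants: 6 (6E,8E)-1-chloroheptadeca-6,8-diene; 10 S-ethyl 3-oxo-3-[(2R)-5-oxooxolan-2-yl]propanethioate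
Product: 15 (5R)-5-[(9E,11E)-3-oxoicosa-9,11-dienoyl]oxolan-2-one, via alkylmagnesium chloride 11 (not isolated), via alkylzinc chloride 12 (not isolated), via silyl enol ether thioester 13 (not isolated), via silyl enol ether ketone 14 (not isolated)
Conditions: (a) 6, Mg, I2 (cat.), THF, 60 °C; ZnCl2 (1.1 equiv), 0 °C to rt; (b) 10, BSA, THF, rt, volatiles removed; (c) solution (a) added to (b), PdCl2(PPh3)2 (5 mol%), THF–toluene, rt; 1 M HCl work-up
Reagents that add atoms: none
Why: Fukuyama coupling: zerovalent palladium, formed from PdCl2(PPh3)2 and the zinc reagent, inserts into the acyl C–S bond of 13, the primary alkyl group moves from zinc to palladium, and reductive elimination forms the bond between C4 (chain CH2) and the C3 carbonyl carbon of 15, which is the exocyclic CH2–C(=O) bond of the target. It is the standard thioester-to-ketone coupling, applied here to a β-silyloxy enoyl thioester; no ring is closed and no stereocentre is formed, the R centre of 10 being carried through under neutral conditions. The step needs chemoselectivity for the thioester over the lactone carbonyl, the enone-type carbonyl and the allylic lactone C–O bond; the low basicity and nucleophilicity of the alkylzinc chloride and the fast insertion into C–S at room temperature should secure it. Transient O-silylation with BSA removes the acidic C2 hydrogens of the β-keto thioester, which would otherwise protonate the zinc reagent, and the acidic work-up returns the β-diketone. Two-electron transmetalation avoids a free primary radical at the chain end, which could cyclise onto the diene.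

Step 6
Reactants: 15 (5R)-5-[(9E,11E)-3-oxoicosa-9,11-dienoyl]oxolan-2-one
Product: 17 (6R)-3,6-dihydroxy-2-[(7E,9E)-octadeca-7,9-dienoyl]cyclohex-2-en-1-one, via hydroxy methyl ester 16 (not isolated)
Conditions: NaOMe (3 equiv), MeOH, 0 °C to 50 °C; then 1 M HCl, 0 °C
Reagents that add atoms: none
Why: Claisen (Dieckmann-type) condensation that copies the polyketide ring closure: methoxide opens the lactone reversibly to 16, the central carbon of the β-diketone anion attacks the ester carbonyl (6-exo-trig), and the strongly acidic triketone leaves the equilibrium as its enolate; the stereocentre is not a reacting atom and should keep its R configuration because the carbonyl next to it is part of the delocalised anion throughout.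

Compound list
1 | 1-phenyl-1H-tetrazole-5-thiol | Sc1nnnn1-c1ccccc1 | starting material
2 | 1-bromo-6-chlorohexane | ClCCCCCCBr | starting material
3 | 5-[(6-chlorohexyl)sulfanyl]-1-phenyl-1H-tetrazole | ClCCCCCCSc1nnnn1-c1ccccc1 | intermediate
4 | 5-[(6-chlorohexyl)sulfonyl]-1-phenyl-1H-tetrazole | ClCCCCCCS(=O)(=O)c1nnnn1-c1ccccc1 | intermediate
5 | (2E)-undec-2-enal | CCCCCCCC/C=C/C=O | starting material
6 | (6E,8E)-1-chloroheptadeca-6,8-diene | CCCCCCCC/C=C/C=C/CCCCCCl | intermediate
7 | (2R)-5-oxooxolane-2-carboxylic acid | OC(=O)[C@H]1CCC(=O)O1 | starting material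
8 | 2,2-dimethyl-1,3-dioxane-4,6-dione (Meldrum's acid) | CC1(C)OC(=O)CC(=O)O1 | starting material
9 | 5-{hydroxy[(2R)-5-oxooxolan-2-yl]methylidene}-2,2-dimethyl-1,3-dioxane-4,6-dione (acyl Meldrum's acid) | CC1(C)OC(=O)C(=C(O)[C@H]2CCC(=O)O2)C(=O)O1 | intermediate
10 | S-ethyl 3-oxo-3-[(2R)-5-oxooxolan-2-yl]propanethioate | CCSC(=O)CC(=O)[C@H]1CCC(=O)O1 | intermediate
11 | [(6E,8E)-heptadeca-6,8-dien-1-yl]magnesium chloride | CCCCCCCC/C=C/C=C/CCCCC[Mg]Cl | intermediate
12 | [(6E,8E)-heptadeca-6,8-dien-1-yl]zinc chloride | CCCCCCCC/C=C/C=C/CCCCC[Zn]Cl | intermediate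
13 | S-ethyl (2Z)-3-[(2R)-5-oxooxolan-2-yl]-3-[(trimethylsilyl)oxy]prop-2-enethioate | CCSC(=O)/C=C(\O[Si](C)(C)C)[C@H]1CCC(=O)O1 | intermediate
14 | (5R)-5-{(1Z,9E,11E)-3-oxo-1-[(trimethylsilyl)oxy]icosa-1,9,11-trien-1-yl}oxolan-2-one | CCCCCCCC/C=C/C=C/CCCCCC(=O)/C=C(\O[Si](C)(C)C)[C@H]1CCC(=O)O1 | intermediate
15 | (5R)-5-[(9E,11E)-3-oxoicosa-9,11-dienoyl]oxolan-2-one | CCCCCCCC/C=C/C=C/CCCCCC(=O)CC(=O)[C@H]1CCC(=O)O1 | intermediate
16 | methyl (4R,13E,15E)-4-hydroxy-5,7-dioxotetracosa-13,15-dienoate | CCCCCCCC/C=C/C=C/CCCCCC(=O)CC(=O)[C@H](O)CCC(=O)OC | intermediate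
17 | (6R)-3,6-dihydroxy-2-[(7E,9E)-octadeca-7,9-dienoyl]cyclohex-2-en-1-one | CCCCCCCC/C=C/C=C/CCCCCC(=O)C1=C(O)CC[C@@H](O)C1=O | target

Total step count: 6. Longest linear sequence: 5 steps (steps 1, 2, 3, 5, 6); the ring-side branch is step 4 followed by steps 5 and 6.

Steps most likely to fail

Step 5. What may go wrong: slow oxidative addition into the electron-rich β-silyloxy enoyl thioester, loss of the silyl group followed by protonation of the zinc reagent, or ionisation of the allylic lactone C–O bond by palladium. Fallback: the same bond is made first on a small acyl unit, and the lactone is attached afterwards. It sets out from alkylmagnesium chloride 11 (made from 6 as in step 5) and from acid 7, and comes back to the route at 15. Alkylmagnesium chloride 11 is added to N-methoxy-N-methylacetamide (THF, 0 °C) to give (8E,10E)-nonadeca-8,10-dien-2-one F1. Acid 7 is treated with 1,1'-carbonyldiimidazole (THF, rt) to give (5R)-5-(1H-imidazole-1-carbonyl)oxolan-2-one F2. The kinetic methyl enolate of F1 (LiN(iPr)2, 2 equiv, THF, −78 °C) is then C-acylated by F2 to give 15.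

Step 6. What may go wrong: partial loss of configuration at the carbinol carbon through an enediolate, retro-Claisen cleavage of the diketone, or sluggish C-acylation by the stabilised diketone anion in warm methoxide. Fallback: the ring is closed at low temperature at the thioester stage and the chain is attached last. It sets out from 10 and comes back at 17. Thioester 10 is treated with LiN(SiMe3)2 (2.2 equiv, THF, −78 to 0 °C) and the resulting dianion is trapped with TBSOTf to give S-ethyl (5R)-2,5-bis[(tert-butyldimethylsilyl)oxy]-6-oxocyclohex-1-ene-1-carbothioate F3. Fukuyama coupling of F3 with alkylzinc chloride 12 (PdCl2(PPh3)2, THF–toluene, rt) should give (6R)-3,6-bis[(tert-butyldimethylsilyl)oxy]-2-[(7E,9E)-octadeca-7,9-dienoyl]cyclohex-2-en-1-one F4. HF·pyridine in THF removes both silyl groups to give 17.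

Step 3. What may go wrong: incomplete E selectivity at the new alkene, and intramolecular alkylation of the sulfonyl carbanion by the chloride. Fallback: the diene is built by cross-coupling instead of olefination. It sets out from 5 and comes back at 6. Takai olefination of 5 (CrCl2, CHI3, THF–dioxane, 0 °C) gives (1E,3E)-1-iodododeca-1,3-diene F5. 5-Chloropent-1-ene is hydroborated with 9-BBN-H (THF, rt) to 9-(5-chloropentyl)-9-borabicyclo[3.3.1]nonane F6. A B-alkyl Suzuki–Miyaura coupling of F5 with F6 (PdCl2(dppf), K3PO4, DMF–THF–H2O, rt) gives 6 with the alkene geometry of F5 retained.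

Further compounds
F1 | step 5 | (8E,10E)-nonadeca-8,10-dien-2-one | CCCCCCCC/C=C/C=C/CCCCCC(C)=O
F2 | step 5 | (5R)-5-(1H-imidazole-1-carbonyl)oxolan-2-one | O=C(n1ccnc1)[C@H]1CCC(=O)O1
F3 | step 6 | S-ethyl (5R)-2,5-bis[(tert-butyldimethylsilyl)oxy]-6-oxocyclohex-1-ene-1-carbothioate | CCSC(=O)C1=C(O[Si](C)(C)C(C)(C)C)CC[C@@H](O[Si](C)(C)C(C)(C)C)C1=O
F4 | step 6 | (6R)-3,6-bis[(tert-butyldimethylsilyl)oxy]-2-[(7E,9E)-octadeca-7,9-dienoyl]cyclohex-2-en-1-one | CCCCCCCC/C=C/C=C/CCCCCC(=O)C1=C(O[Si](C)(C)C(C)(C)C)CC[C@@H](O[Si](C)(C)C(C)(C)C)C1=O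
F5 | step 3 | (1E,3E)-1-iodododeca-1,3-diene | CCCCCCCC/C=C/C=C/I
F6 | step 3 | 9-(5-chloropentyl)-9-borabicyclo[3.3.1]nonane | ClCCCCCB1C2CCCC1CCC2
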